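**Retrosynthetic overview**
1. Luzonoid A ⇒ (desilylation, 7-O-p-coumaroylation, 1-O-isovalerylation) the cis-fused iridoid lactol with a free 7-OH; its C10 and C11 carbinols come from a C10 aldehyde and a C11 methyl ester.
2. Dihydropyran ring (C1, O2, C3, C4, C5, C9) ⇒ lactolisation of a C1 aldehyde with the C3 enol obtained by formylating the C4 methylene of an acetate arm on C5.
3. 8α-OH and 9-H ⇒ SmI2 opening of a C8–C9 α-epoxy aldehyde, made from the C8=C9 enal by nucleophilic epoxidation anti to O7.
4. The strategy rests on the cyclopentane C5–C6–C7–C8–C9, which carries oxygen at C7, the one-carbon branches C10 (on C8) and C1 (on C9) and the C4 chain on C5; it is cut at C5–C9 and C7–C8 into enal 3 (C7, C6, C5, C4, C11) and alkynyl acetal 7 (C1, C9, C8, C10) by a nickel-catalysed intermolecular reductive (3+2) cycloaddition.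
5. Ring order: cyclopentene first (step 4), dihydropyran second (step 13); the absolute configuration comes from a lipase resolution of the cyclopentenol (step 5).

Key step: step 4

Assumption: atoms carry iridoid numbers in every intermediate; α is the cyclopentane face that bears the C4 chain on C5, β the face of H5 and H9.
Assumption: the nickel step is taken to give mainly the 5,7-trans alcohol (a cis epimer would be removed by chromatography), and the lipase is taken to acylate the 7R enantiomer faster.
Assumption: racemates are written as the dot-joined pair of enantiomers; lactols and their silyl ethers are expected as anomer mixtures and are written without a descriptor at C1.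

**Route**

Step 1
Reactants: 1 methyl but-3-enoate; 2 (E)-but-2-enal (crotonaldehyde, in excess)
Product: 3 methyl (E)-5-oxopent-3-enoate
Conditions: second-generation Hoveyda–Grubbs catalyst RuCl2(H2IMes)(=CH-C6H4-2-OiPr) (cat.), CH2Cl2, 40 °C
Reagents that add atoms: none
Why: Olefin cross-metathesis of a terminal alkene with an excess of an electron-poor enal should be E-selective and loses only propene; because the C4 methylene of 3 is doubly activated, the enal is to be used at once.

Step 2
Reactants: 4 3,3-diethoxyprop-1-yne
Product: 6 4,4-diethoxybut-2-yn-1-ol, via lithium acetylide 5 (not isolated)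
Conditions: n-BuLi, THF, −78 °C; (CH2O)n, −78 °C to rt; H2O
Reagents that add atoms: formaldehyde (from paraformaldehyde), C=O
Why: Hydroxymethylation of a lithium acetylide with formaldehyde is routine, and starting from the commercial alkynyl acetal avoids having to displace alkoxide from an orthoformate with an acetylide.

Step 3
Reactants: 6 4,4-diethoxybut-2-yn-1-ol
Product: 7 1-{[(4,4-diethoxybut-2-yn-1-yl)oxy]methyl}-4-methoxybenzene (PMB ether of 6)
Conditions: NaH, 4-MeOC6H4CH2Cl, Bu4NI (cat.), THF–DMF, 0 °C to rt
Reagents that add atoms: 4-methoxybenzyl chloride, COc1ccc(CCl)cc1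
Why: Williamson etherification of the primary propargylic alkoxide; PMB is chosen over benzyl because it can later be removed oxidatively without touching the ring alkene.

Step 4
Reactants: 3 methyl (E)-5-oxopent-3-enoate; 7 PMB ether of 4,4-diethoxybut-2-yn-1-ol
Product: 8 racemic methyl 2-[(1R*,4S*)-3-(diethoxymethyl)-4-hydroxy-2-{[(4-methoxyphenyl)methoxy]methyl}cyclopent-2-en-1-yl]acetate (5,7-trans: 7-OH anti to the C4 chain on C5)
Conditions: Ni(cod)2 (10 mol %), PBu3 (20 mol %), Et3B, THF–MeOH, 50 °C
Reagents that add atoms: none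
Why: Zerovalent nickel binds enal and alkyne and couples them by oxidative cyclization, joining the enal β-carbon C5 to alkyne carbon C9 in an O-bound nickel enolate metallacycle; methanol protonates the enolate at C6, the alkenyl–nickel bond adds to the C7 aldehyde, and Et3B returns the catalyst to zerovalent nickel by ethyl transfer and β-hydride elimination. This is the known nickel-catalysed intermolecular reductive (3+2) cycloaddition of enals with alkynes, applied here to an alkyne with a propargylic ether and a propargylic acetal. The cyclopentene ring closes in the second C–C bond formation, a 5-exo addition of the C8–Ni bond to the tethered C7=O. C5 is formed as a racemate (resolved in step 5); C7 is set relative to C5 in the carbonyl insertion, where the nickel-bound oxygen should turn away from the pseudoaxial C5 side chain and give the 5,7-trans alcohol. The step needs one regiochemistry (C5–C9 and C7–C8): the unbranched CH2OPMB terminus is the smaller one and should take the new C–C bond in the oxidative cyclization, while the branched, more electron-poor diethoxymethyl terminus stays on nickel and ends up on C8.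

Step 5
Reactants: 8 racemic 5,7-trans cyclopentenol
Product: 9 methyl 2-[(1R,4S)-3-(diethoxymethyl)-4-hydroxy-2-{[(4-methoxyphenyl)methoxy]methyl}cyclopent-2-en-1-yl]acetate (5R,7S in iridoid numbering; recovered alcohol)
Conditions: Burkholderia cepacia lipase (Amano PS, immobilised), vinyl acetate, t-BuOMe, 30 °C, stopped slightly beyond half conversion; chromatography
Reagents that add atoms: none
Why: Lipase-catalysed kinetic resolution by acyl transfer; by the empirical size rule for secondary alcohols (large group = the substituted C8 side) the 7R enantiomer should be acetylated faster, leaving the 5R,7S alcohol, which fixes the absolute configuration of C5 and C7.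

Step 6
Reactants: 9 (5R,7S)-cyclopentenol
Product: 10 7-O-pivalate of 9
Conditions: t-BuCOCl, pyridine, DMAP (cat.), CH2Cl2, 0 °C to rt
Reagents that add atoms: pivaloyl chloride, CC(C)(C)C(=O)Cl
Why: Acylation of the secondary allylic alcohol; the pivalate has no α-hydrogen (so it survives the later LDA step), shields the β face next to C8, and is removed for free in the i-Bu2AlH step.

Step 7
Reactants: 10 pivalate PMB ether
Product: 11 allylic alcohol (C1 as CH2OH on C9; 7β-OPiv; C10 diethyl acetal on C8)
Conditions: DDQ, CH2Cl2–pH 7 buffer, 0 °C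
Reagents that add atoms: none
Why: Oxidative cleavage of the PMB ether by DDQ is selective for the electron-rich benzyl group and leaves the acetal, both esters and the tetrasubstituted alkene intact.

Step 8
Reactants: 11 allylic alcohol
Product: 12 enal (C1 aldehyde on C9, conjugated with C8=C9)
Conditions: MnO2, CH2Cl2, rt
Reagents that add atoms: none
Why: MnO2 oxidises the primary allylic alcohol to the enal under neutral conditions without over-oxidation.

Step 9
Reactants: 12 enal
Product: 13 8,9-α-epoxy aldehyde (epoxide oxygen on the face of the C4 chain, anti to 7-OPiv)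
Conditions: 30% aq H2O2, K2CO3, MeOH, 0 °C
Reagents that add atoms: hydrogen peroxide, OO
Why: Weitz–Scheffer nucleophilic epoxidation; hydroperoxide should add to the β-carbon C8 anti to the neighbouring 7β-pivaloyloxy group, and the enolate then closes the epoxide on the same (α) face, which sets the C8 oxygen.

Step 10
Reactants: 13 epoxy aldehyde
Product: 14 β-hydroxy aldehyde (8α-OH, 9β-H, C1 aldehyde on C9)
Conditions: SmI2 (2.2 equiv), THF–MeOH, −90 °C; pH 7 buffer
Reagents that add atoms: none
Why: Reductive cleavage of an α,β-epoxy carbonyl compound by SmI2: the ketyl at C1 breaks the Cα–O bond (C9–O) so that oxygen stays on C8, and methanol protonates the trivalent samarium enolate at low temperature, expected on the β face away from the samarium alkoxide and the C5 chain (a 9-epimer would still be corrected in step 13).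

Step 11
Reactants: 14 β-hydroxy aldehyde
Product: 15 C1 diethyl acetal of 14 (bis-acetal)
Conditions: HC(OEt)3, EtOH, PPTS (cat.), rt
Reagents that add atoms: triethyl orthoformate, CCOC(OCC)OCC; ethanol, CCO
Why: Mild orthoformate acetalisation masks the C1 aldehyde for the enolate step without dehydrating the aldol, and ethanol keeps the C1 and C10 acetals identical.

Step 12
Reactants: 15 bis-acetal
Product: 17 α-hydroxymethylene ester (C3 enol on C4 of 15), via dilithium enolate alkoxide 16 (not isolated)
Conditions: LDA (3.3 equiv), THF, −78 °C; HCO2Me, −78 to −30 °C; AcOH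
Reagents that add atoms: methyl formate, COC=O
Why: Claisen formylation of the ester enolate introduces C3; the extra base covers the tertiary C8 hydroxyl, enolate formation protects the ester from that alkoxide, and the pivalate cannot be enolised.

Step 13
Reactants: 17 hydroxymethylene ester
Product: 19 cis-fused lactol aldehyde (C1 hemiacetal; C3=C4 enol ether; C11 methyl ester; C10 aldehyde; 7β-OPiv; 8α-OH), via open-chain dialdehyde enol 18 (not isolated)
Conditions: 2 M aq HCl–THF, rt
Reagents that add atoms: water, O
Why: Acid hydrolysis frees the C1 and C10 aldehydes and the C3 enol oxygen adds to C1 to close the dihydropyran (6-exo hemiacetalisation); only the cis-fused lactol is a stable sink and C9 can epimerise through the open aldehyde, so 9β-H is secured here.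

Step 14
Reactants: 19 lactol aldehyde
Product: 20 1-O-triethylsilyl acetal of 19
Conditions: Et3SiCl, imidazole, CH2Cl2, 0 °C
Reagents that add atoms: chlorotriethylsilane, CC[Si](CC)(CC)Cl
Why: Silylation of the lactol hydroxyl (the most acidic and accessible OH; the tertiary C8-OH does not react) locks the ring so that it cannot open to an aldehyde during hydride reduction.

Step 15
Reactants: 20 silyl acetal
Product: 21 tetraol (7β-OH, 8α-OH, C10 CH2OH, C11 CH2OH; 1-O-SiEt3)
Conditions: i-Bu2AlH (excess), CH2Cl2, −78 to −20 °C; aq KNaC4H4O6 (potassium sodium tartrate)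
Reagents that add atoms: none
Why: i-Bu2AlH reduces the C10 aldehyde, reduces the conjugated C11 ester 1,2 to the allylic alcohol and cleaves the pivalate in one operation, while the silyl acetal is inert to hydride.

Step 16
Reactants: 21 tetraol
Product: 22 10,11-bis-O-TBS ether of 21
Conditions: t-BuMe2SiCl (2.2 equiv), imidazole, DMF, −20 to 0 °C
Reagents that add atoms: tert-butyldimethylsilyl chloride, CC(C)(C)[Si](C)(C)Cl
Why: The two primary alcohols are silylated selectively over the hindered secondary C7-OH (next to the quaternary C8) and the tertiary C8-OH.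

Step 17
Reactants: 22 bis-TBS ether
Product: 23 lactol (1-OH; 10,11-bis-OTBS; 7-OH, 8-OH free)
Conditions: Bu4NF–AcOH (1:1), THF, −40 °C
Reagents that add atoms: none
Why: Buffered fluoride at low temperature cleaves the anomeric triethylsilyl ether (a lactolate is the better leaving group and the group is the smaller silyl) much faster than the primary TBS ethers.

Step 18
Reactants: 23 lactol
Product: 24 1β-O-isovaleryl ester (1S; 10,11-bis-OTBS; 7-OH free)
Conditions: isovaleryl chloride (1.1 equiv), pyridine, CH2Cl2, −30 °C
Reagents that add atoms: 3-methylbutanoyl chloride, CC(C)CC(=O)Cl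
Why: The lactol hydroxyl is acylated in preference to the neopentyl-type C7-OH and the tertiary C8-OH; the anomers interconvert, and the ester should go onto the convex face, trans to the C9–C8 bond and pseudoaxial (anomeric effect), which is the 1β configuration of the target.

Step 19
Reactants: 25 p-coumaric acid
Product: 27 (E)-3-[4-(tert-butyldimethylsilyloxy)phenyl]prop-2-enoic acid, via silyl ester 26 (not isolated)
Conditions: t-BuMe2SiCl (2.5 equiv), imidazole, DMF, rt; AcOH–THF–H2O
Reagents that add atoms: tert-butyldimethylsilyl chloride, CC(C)(C)[Si](C)(C)Cl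
Why: Both acidic groups are silylated and the labile silyl ester is then hydrolysed under mild acid, to which the aryl silyl ether is stable.

Step 20
Reactants: 24 1-O-isovaleryl alcohol; 27 silyl-protected p-coumaric acid
Product: 29 tris-TBS luzonoid A (10-O, 11-O and phenol silylated), via mixed anhydride 28 (not isolated)
Conditions: 27, 2,4,6-Cl3C6H2COCl, Et3N, THF, rt; then 24, DMAP, toluene, rt to 40 °C
Reagents that add atoms: none
Why: Yamaguchi esterification suits the hindered secondary C7-OH; the alcohol attacks the unhindered cinnamoyl carbonyl of the mixed anhydride and the C7–O bond is untouched, so configuration at C7 is retained.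

Step 21
Reactants: 29 tris-TBS luzonoid A
Product: 30 luzonoid A
Conditions: Bu4NF–AcOH (1:1, excess), THF, 0 °C to rt
Reagents that add atoms: none
Why: Buffered fluoride removes the aryl and the two primary silyl ethers under near-neutral conditions that should spare the acyloxy acetal, the coumarate and the acid-sensitive enol ether and suppress acyl migration.

**Compound list**
1 | methyl but-3-enoate | C=CCC(=O)OC | starting material
2 | (E)-but-2-enal (crotonaldehyde) | C/C=C/C=O | starting material
3 | methyl (E)-5-oxopent-3-enoate | O=C/C=C/CC(=O)OC | intermediate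
4 | 3,3-diethoxyprop-1-yne | C#CC(OCC)OCC | starting material
5 | lithium 3,3-diethoxyprop-1-yn-1-ide (not isolated) | [Li]C#CC(OCC)OCC | intermediate
6 | 4,4-diethoxybut-2-yn-1-ol | OCC#CC(OCC)OCC | intermediate
7 | 1-{[(4,4-diethoxybut-2-yn-1-yl)oxy]methyl}-4-methoxybenzene | COc1ccc(COCC#CC(OCC)OCC)cc1 | intermediate
8 | racemic 5,7-trans cyclopentenol, methyl 2-[(1R*,4S*)-3-(diethoxymethyl)-4-hydroxy-2-{[(4-methoxyphenyl)methoxy]methyl}cyclopent-2-en-1-yl]acetate | COC(=O)C[C@H]1C[C@H](O)C(C(OCC)OCC)=C1COCc1ccc(OC)cc1.COC(=O)C[C@@H]1C[C@@H](O)C(C(OCC)OCC)=C1COCc1ccc(OC)cc1 | intermediate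
9 | (1R,4S) enantiomer of 8 (5R,7S in iridoid numbering) | COC(=O)C[C@H]1C[C@H](O)C(C(OCC)OCC)=C1COCc1ccc(OC)cc1 | intermediate
10 | 7β-O-pivalate of 9 | COC(=O)C[C@H]1C[C@H](OC(=O)C(C)(C)C)C(C(OCC)OCC)=C1COCc1ccc(OC)cc1 | intermediate
11 | allylic alcohol (10 without PMB) | COC(=O)C[C@H]1C[C@H](OC(=O)C(C)(C)C)C(C(OCC)OCC)=C1CO | intermediate
12 | enal (C1 aldehyde on C9, C8=C9) | COC(=O)C[C@H]1C[C@H](OC(=O)C(C)(C)C)C(C(OCC)OCC)=C1C=O | intermediate
13 | 8,9-α-epoxy aldehyde | COC(=O)C[C@H]1C[C@H](OC(=O)C(C)(C)C)[C@@]2(C(OCC)OCC)O[C@@]12C=O | intermediate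
14 | β-hydroxy aldehyde (8α-OH, 9β-H) | COC(=O)C[C@H]1C[C@H](OC(=O)C(C)(C)C)[C@](O)(C(OCC)OCC)[C@H]1C=O | intermediate
15 | C1 diethyl acetal of 14 | COC(=O)C[C@H]1C[C@H](OC(=O)C(C)(C)C)[C@](O)(C(OCC)OCC)[C@H]1C(OCC)OCC | intermediate
16 | dilithium C8-alkoxide C4-ester enolate of 15 (not isolated) | COC(O[Li])=C[C@H]1C[C@H](OC(=O)C(C)(C)C)[C@](O[Li])(C(OCC)OCC)[C@H]1C(OCC)OCC | intermediate
17 | α-hydroxymethylene ester (C3 enol on C4; enol geometry open) | COC(=O)C(=CO)[C@H]1C[C@H](OC(=O)C(C)(C)C)[C@](O)(C(OCC)OCC)[C@H]1C(OCC)OCC | intermediate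
18 | open-chain C1,C10-dialdehyde with C3 enol (not isolated) | COC(=O)C(=CO)[C@H]1C[C@H](OC(=O)C(C)(C)C)[C@](O)(C=O)[C@H]1C=O | intermediate
19 | cis-fused lactol aldehyde (1-OH, C11 CO2Me, C10 CHO, 7β-OPiv, 8α-OH) | OC1OC=C(C(=O)OC)[C@H]2C[C@H](OC(=O)C(C)(C)C)[C@](O)(C=O)[C@@H]12 | intermediate
20 | 1-O-triethylsilyl acetal of 19 | CC[Si](CC)(CC)OC1OC=C(C(=O)OC)[C@H]2C[C@H](OC(=O)C(C)(C)C)[C@](O)(C=O)[C@@H]12 | intermediate
21 | tetraol (7β-OH, 8α-OH, 10-OH, 11-OH; 1-O-SiEt3) | CC[Si](CC)(CC)OC1OC=C(CO)[C@H]2C[C@H](O)[C@](O)(CO)[C@@H]12 | intermediate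
22 | 10,11-bis-O-TBS ether of 21 | CC[Si](CC)(CC)OC1OC=C(CO[Si](C)(C)C(C)(C)C)[C@H]2C[C@H](O)[C@](O)(CO[Si](C)(C)C(C)(C)C)[C@@H]12 | intermediate
23 | lactol (1-OH; 10,11-bis-OTBS) | OC1OC=C(CO[Si](C)(C)C(C)(C)C)[C@H]2C[C@H](O)[C@](O)(CO[Si](C)(C)C(C)(C)C)[C@@H]12 | intermediate
24 | 1β-O-isovaleryl ester of 23 | CC(C)CC(=O)O[C@@H]1OC=C(CO[Si](C)(C)C(C)(C)C)[C@H]2C[C@H](O)[C@](O)(CO[Si](C)(C)C(C)(C)C)[C@@H]12 | intermediate
25 | p-coumaric acid | OC(=O)/C=C/c1ccc(O)cc1 | starting material
26 | tert-butyldimethylsilyl (E)-3-[4-(tert-butyldimethylsilyloxy)phenyl]prop-2-enoate (not isolated) | CC(C)(C)[Si](C)(C)OC(=O)/C=C/c1ccc(O[Si](C)(C)C(C)(C)C)cc1 | intermediate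
27 | (E)-3-[4-(tert-butyldimethylsilyloxy)phenyl]prop-2-enoic acid | OC(=O)/C=C/c1ccc(O[Si](C)(C)C(C)(C)C)cc1 | intermediate
28 | mixed anhydride of 27 with 2,4,6-trichlorobenzoic acid (not isolated) | O=C(/C=C/c1ccc(O[Si](C)(C)C(C)(C)C)cc1)OC(=O)c1c(Cl)cc(Cl)cc1Cl | intermediate
29 | tris-TBS luzonoid A | CC(C)CC(=O)O[C@@H]1OC=C(CO[Si](C)(C)C(C)(C)C)[C@H]2C[C@H](OC(=O)/C=C/c3ccc(O[Si](C)(C)C(C)(C)C)cc3)[C@](O)(CO[Si](C)(C)C(C)(C)C)[C@@H]12 | intermediate
30 | luzonoid A (1S,5S,7S,8R,9S) | CC(C)CC(=O)O[C@@H]1OC=C(CO)[C@H]2C[C@H](OC(=O)/C=C/c3ccc(O)cc3)[C@](O)(CO)[C@@H]12 | target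

**Step count**
Total: 21 steps. Longest linear sequence: 19 steps (steps 2–18, 20, 21).

**Steps most likely to fail**

Step 4. The two alkyne termini may not be differentiated well enough in the oxidative cyclization (loss of regiocontrol), ethoxide may be lost from the alkenyl–nickel intermediate (β-alkoxide elimination), and the acidic enal may isomerise under the basic nickel alkoxide. The fallback removes the regiochemical question from the nickel step: enal 3 is combined under the same conditions with the symmetrical commercial alkyne 1,1,4,4-tetraethoxybut-2-yne (CCOC(OCC)C#CC(OCC)OCC), which should give the racemic bis(diethoxymethyl)cyclopentenol F1. Lipase resolution as in step 5 leaves the 5R,7S bis-acetal alcohol F2, and pivaloylation gives the bis-acetal pivalate F3. Mild acid (PPTS, wet acetone) should then hydrolyse only the C1 acetal, which is remote from the pivalate, because the remaining acetal is deactivated once the enal is formed; the route is rejoined at 12. The C1/C10 differentiation is thus moved from the nickel step to an acetal hydrolysis, and steps 2, 3, 7 and 8 are bypassed.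

Step 9. Conjugate addition of hydroperoxide to the fully substituted β-carbon may be slow (with competing attack at the aldehyde), or facial control may be lost. The fallback epoxidises with an electrophilic oxidant before the aldehyde is unveiled: from PMB ether 10, mCPBA/NaHCO3 in CH2Cl2 (approach anti to the pivalate) gives the α-epoxide PMB ether F4, DDQ gives the epoxy alcohol F5, and Dess–Martin periodinane oxidises it to 13.

Step 10. The aldehyde may be reduced or pinacol-coupled by SmI2, the samarium aldolate may undergo retro-aldol cleavage or lose water, and C9 may be protonated from the α face. The fallback opens the epoxide at the alcohol oxidation state by two-electron chemistry: from 13, NaBH4 gives the epoxy alcohol F5, and I2/PPh3/imidazole gives the epoxy iodide F6. Zinc dust in EtOH then gives, by reductive elimination, the tertiary allylic alcohol with an exocyclic C9=C1 methylene F7. Hydroboration (9-BBN, then NaBO3) gives the 1,3-diol F8, and TEMPO/PhI(OAc)2 oxidises the primary alcohol to 14.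

Further compounds
F1 | step 4 | racemic methyl 2-[(1R*,4S*)-2,3-bis(diethoxymethyl)-4-hydroxycyclopent-2-en-1-yl]acetate | COC(=O)C[C@H]1C[C@H](O)C(C(OCC)OCC)=C1C(OCC)OCC.COC(=O)C[C@@H]1C[C@@H](O)C(C(OCC)OCC)=C1C(OCC)OCC
F2 | step 4 | (1R,4S) enantiomer of F1 (5R,7S in iridoid numbering) | COC(=O)C[C@H]1C[C@H](O)C(C(OCC)OCC)=C1C(OCC)OCC
F3 | step 4 | 7β-O-pivalate of F2 | COC(=O)C[C@H]1C[C@H](OC(=O)C(C)(C)C)C(C(OCC)OCC)=C1C(OCC)OCC
F4 | step 9 | 8,9-α-epoxide of PMB ether 10 | COC(=O)C[C@H]1C[C@H](OC(=O)C(C)(C)C)[C@@]2(C(OCC)OCC)O[C@@]12COCc1ccc(OC)cc1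
F5 | step 9 | 8,9-α-epoxy alcohol (C1 as CH2OH) | COC(=O)C[C@H]1C[C@H](OC(=O)C(C)(C)C)[C@@]2(C(OCC)OCC)O[C@@]12CO
F6 | step 10 | 8,9-α-epoxy iodide (C1 as CH2I) | COC(=O)C[C@H]1C[C@H](OC(=O)C(C)(C)C)[C@@]2(C(OCC)OCC)O[C@@]12CI
F7 | step 10 | tertiary allylic alcohol with exocyclic C9=C1 methylene (8α-OH) | COC(=O)C[C@H]1C[C@H](OC(=O)C(C)(C)C)[C@](O)(C(OCC)OCC)C1=C
F8 | step 10 | 1,3-diol (C1 CH2OH on C9, 9β-H, 8α-OH) | COC(=O)C[C@H]1C[C@H](OC(=O)C(C)(C)C)[C@](O)(C(OCC)OCC)[C@H]1CO
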